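The readings come from a simulation with constants of no real substance.

Count turnovers, not percent.

common to all: left-handed substrate 0.020 M; right-handed substrate 0.020 M
- south: partner 0.060 M; protic impurity 4 mM; free catalyst 10 µM; run made earlier
- north: partner 0.060 M; protic impurity 4 mM; free catalyst 15 µM; run made earlier
- flask: partner 0.0600 M; protic impurity 4.00 mM; free catalyst 20 µM; time 12 min

- south (time / min: left-handed substrate / %, right-handed substrate / %, left-handed product / %): 1.00: 48.8, 49.8, 1.3; 2.00: 48.5, 50.2, 1.7; 2.50: 48.1, 49.8, 1.0; 4.00: 48.5, 50.3, 2.0; 6.00: 47.6, 49.5, 2.3; 10.0: 47.0, 49.6, 2.6; 15.0: 46.7, 49.8, 3.5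
- north (time / min: left-handed substrate / %, right-handed substrate / %, left-handed product / %): 1.00: 48.7, 49.9, 1.0; 2.00: 47.5, 49.6, 2.2; 2.50: 48.0, 50.0, 2.6; 4.00: 47.1, 50.1, 2.7; 6.00: 46.6, 49.1, 3.4; 10.0: 45.9, 49.0, 4.1; 15.0: 45.5, 49.7, 4.9

(readings scatter by 0.3 percentage points)

- part of the left-handed substrate and right-handed substrate charged together that has reacted at 12 min
- excess of left-handed product over right-handed product in the product at 12 min
- excess of right-handed substrate over left-handed substrate among what is left of the two at 12 min

- free catalyst is single-handed; left-handed substrate and right-handed substrate are mirror images of each other, charged as a racemate, each of them at the stated concentration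
- the analysis behind the earlier runs scatters by 0.3 percentage points, standard deviation
- an excess is the difference of the two amounts in percent of their sum
- an excess is below zero if the other one leads

Call n the turnover number: left-handed product formed per free catalyst charged, at a given time. At 15.0 min the south run reads 140. The north run, with 1.50 times the catalyst, reads 131. One count therefore serves both runs, within the scatter.

Pooled, the two runs read 107 at 10.0 min and 134 at 15.0 min. If the same count holds in the flask, its left-handed product is n times the charged c(free catalyst) over the summed substrate charge. At 12 min this gives an estimated lower bound of 5.36% and an estimated upper bound of 6.72%.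

A straight line between the counts tightens this. It gives the turnover number at the asked time, 118, and so an estimate of 5.90% of left-handed product in the flask.

Right-handed product goes unread, but it shows as the shortfall of the substrate gap against left-handed product. At 15.0 min that shortfall is a noisy 0.131 of the left-handed product. My bracket for the reacted part of the flask thus runs from 5.90% to 6.68%.

The forecast says 6.5%, 82% and 5.7%, on the ground that left-handed conversion “scales roughly with catalyst”. Its 6.5% stands inside the bracket.

The flask gives 6.25%, 83.8% and 5.58%, also inside.

    2 free catalyst ⇌ resting dimer, settled at all times (K = 16000 /M)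
    partner + protic impurity → quenched reagent (k = 1.40 /M/s)
    partner + catalyst intermediate B → free catalyst + right-handed product (k = 15.0 /M/s)
    free catalyst + right-handed substrate ⇌ catalyst intermediate B (K = 14.0 /M, k = 29000 /M/s)
    partner + catalyst intermediate A → free catalyst + left-handed product (k = 37.0 /M/s)
    2 partner → homo dimer (k = 0.200 /M/s)
    free catalyst + left-handed substrate ⇌ catalyst intermediate A (K = 68.0 /M, k = 40000 /M/s)

The flask holds 5.72% of left-handed product at 12 min, a turnover number of 114 against the carried 118. The neighbour flask, charged with 5.0 × 10⁻⁶ M of free catalyst, is reckoned at 1.48%. It holds 1.61%, a turnover number of 129, with 1.75% reacted. Resting dimer, the catalyst's off-cycle form, holds 8.67% of the catalyst in the flask and 2.27% in the neighbour.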